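## Retrosynthetic overview

1. Ring numbering as cyclohexa-2,4-dien-1-one (C1 = C=O, C2/C5 = CH, C3/C4 = C–OMe, C6 = quaternary carbon). End game: acetate ⇐ silyl ether exchange; 2,4-dienone ⇐ DDQ dehydrogenation of the silyl dienol ether of 3,4-dimethoxycyclohex-3-enone 16.
2. Key disconnection C5–C6: 16 ⇐ 3-methoxy-3-(1-methoxyvinyl)cyclobutanone 15 by Lewis-acid ring expansion (net 1,3-shift of C6 from C3 to C5). This closes the six-membered ring and sets the C6 stereocentre.
3. 15 ⇐ [2+2] of an allyl(alkyl)ketene (C1, C6) with 2,3-dimethoxybuta-1,3-diene (C2–C5 with both methoxy groups); ketene ⇐ α-allylated acid 11.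
4. 11 ⇐ syn-crotylboration of 3,4-dimethoxybenzaldehyde (both side-chain stereocentres), hydroboration/oxidation, dianion allylation.
5. Enabling feature: the ring's C2=C3(OMe)–C4(OMe)=C5 bis(enol ether) flanked by the C1 ketone and C6. The C3 methoxy makes the cyclobutanone a donor–acceptor ring whose C3–C6 bond ionises, and the C4(OMe)=C5 vinyl unit relays the cation to C5, where the C1/C6 enolate recloses. Ring order: arene (starting material), temporary four-membered ring (step 6), six-membered ring (step 7).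

Key step: step 7

Remark on the chemistry: the (R)-configured phosphoric acid in step 1 is taken to direct Re-face crotylation of the aryl aldehyde; if the sense is opposite, the antipodal catalyst is used.

## Route

Step 1
Reactants: 1 3,4-dimethoxybenzaldehyde; 2 (Z)-crotylboronic acid pinacol ester
Product: 4 (1R,2S)-1-(3,4-dimethoxyphenyl)-2-methylbut-3-en-1-ol, via borate ester 3 (not isolated)
Conditions: (R)-TRIP phosphoric acid (5 mol%), toluene, 4 Å MS, −30 °C; aq. NaHCO3
Reagents that add atoms: none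
Why: Chiral phosphoric acid-catalysed crotylboration through a closed six-membered chair transition state, in which the (Z)-boronate geometry should give the syn carbinol/methyl relationship and the catalyst should select the aldehyde Re face, setting (1R) and (2S).

Step 2
Reactants: 4 (1R,2S)-1-(3,4-dimethoxyphenyl)-2-methylbut-3-en-1-ol
Product: 5 tert-butyl{[(1R,2S)-1-(3,4-dimethoxyphenyl)-2-methylbut-3-en-1-yl]oxy}dimethylsilane
Conditions: TBSCl, imidazole, DMF, rt
Reagents that add atoms: tert-butyldimethylsilyl chloride, CC(C)(C)[Si](C)(C)Cl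
Why: Standard silylation of a secondary benzylic alcohol; a silyl ether is carried because the dianion alkylation of step 5 would not tolerate the acetate.

Step 3
Reactants: 5 tert-butyl{[(1R,2S)-1-(3,4-dimethoxyphenyl)-2-methylbut-3-en-1-yl]oxy}dimethylsilane
Product: 7 (3S,4R)-4-[(tert-butyldimethylsilyl)oxy]-4-(3,4-dimethoxyphenyl)-3-methylbutan-1-ol, via alkylborane 6 (not isolated)
Conditions: 9-BBN, THF, 0 °C → rt; then NaOH, H2O2, 0 °C → rt
Reagents that add atoms: hydrogen peroxide, OO
Why: Anti-Markovnikov hydroboration–oxidation of the monosubstituted alkene with a bulky borane; no stereocentre is touched.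

Step 4
Reactants: 7 (3S,4R)-4-[(tert-butyldimethylsilyl)oxy]-4-(3,4-dimethoxyphenyl)-3-methylbutan-1-ol
Product: 9 (3S,4R)-4-[(tert-butyldimethylsilyl)oxy]-4-(3,4-dimethoxyphenyl)-3-methylbutanoic acid, via aldehyde 8 (not isolated)
Conditions: TEMPO (cat.), PhI(OAc)2, MeCN/H2O, rt
Reagents that add atoms: water, O
Why: Nitroxyl-catalysed oxidation of the primary alcohol through the aldehyde hydrate to the acid under near-neutral conditions that should spare the silyl ether and the electron-rich arene.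

Step 5
Reactants: 9 (3S,4R)-4-[(tert-butyldimethylsilyl)oxy]-4-(3,4-dimethoxyphenyl)-3-methylbutanoic acid
Product: 11 2-[(1R,2S)-1-[(tert-butyldimethylsilyl)oxy]-1-(3,4-dimethoxyphenyl)propan-2-yl]pent-4-enoic acid (C2 epimer mixture), via dilithium enediolate 10 (not isolated)
Conditions: LDA (2.2 equiv), THF, −78 → 0 °C; DMPU, allyl bromide, −78 °C → rt; aq. HCl work-up
Reagents that add atoms: allyl bromide, C=CCBr
Why: Alkylation of a carboxylic acid dianion with allyl bromide; the new α-stereocentre is uncontrolled, which is immaterial because this carbon becomes sp2 in the ketene of step 6.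

Step 6
Reactants: 11 2-[(1R,2S)-1-[(tert-butyldimethylsilyl)oxy]-1-(3,4-dimethoxyphenyl)propan-2-yl]pent-4-enoic acid; 12 2,3-dimethoxybuta-1,3-diene
Product: 15 2-allyl-3-methoxy-3-(1-methoxyvinyl)-2-[(1R,2S)-1-[(tert-butyldimethylsilyl)oxy]-1-(3,4-dimethoxyphenyl)propan-2-yl]cyclobutan-1-one (C2/C3 diastereomer mixture), via acyl chloride 13 (not isolated), via ketene 14 (not isolated)
Conditions: (COCl)2, DMF (cat.), CH2Cl2, 0 °C → rt, evaporate; then 12 (4 equiv), Et3N, MeCN, 70 °C, slow addition of the acyl chloride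
Reagents that add atoms: none
Why: Dehydrohalogenation to the dialkylketene and thermal ketene–enol ether [2+2] cycloaddition, in which the nucleophilic CH2 terminus of one enol ether unit of 12 bonds to the ketene carbonyl carbon to give the 3-alkoxycyclobutanone; the two new ring stereocentres are uncontrolled and both are erased or reset in step 7.

Step 7
Reactants: 15 2-allyl-3-methoxy-3-(1-methoxyvinyl)-2-[(1R,2S)-1-[(tert-butyldimethylsilyl)oxy]-1-(3,4-dimethoxyphenyl)propan-2-yl]cyclobutan-1-one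
Product: 16 (6S)-6-allyl-6-[(1R,2S)-1-[(tert-butyldimethylsilyl)oxy]-1-(3,4-dimethoxyphenyl)propan-2-yl]-3,4-dimethoxycyclohex-3-en-1-one
Conditions: BF3·OEt2 (0.2 equiv), CH2Cl2, −78 → −40 °C; Et3N quench
Reagents that add atoms: none
Why: Proposed new method: BF3 on the carbonyl oxygen should heterolyse the donor–acceptor C2–C3 bond of 15 (the bond between the two fully substituted ring carbons) to a 1,4-zwitterion made of a boron enolate and a methoxy-oxocarbenium ion that is vinylogous through the 1-methoxyvinyl group (a 2-methoxyallyl cation), and re-closure of the enolate carbon on the remote vinyl CH2 instead of the oxocarbenium carbon gives the cyclohex-3-enone, a net 1,3-shift in which the old C2 becomes C6 and the vinyl CH2 becomes C5. The closest known reaction types are the Lewis-acid opening of 3-alkoxycyclobutanones to 1,4-zwitterions that enter formal [4+2] cycloadditions, the vinylcyclobutane-to-cyclohexene rearrangement and the conjugate addition of enolates to α,β-unsaturated oxocarbenium ions. The six-membered ring closes in a 6-(enolendo)-endo-trig mode, with both the enolate C=C and the attacked C=C endocyclic. The C6 stereocentre is created from a planar enolate, so the diastereomer mixture of 15 converges, and its configuration is set by the adjacent methyl-bearing stereocentre: with that C–H eclipsing the enolate (allylic 1,3-strain), the cationic terminus should approach the face anti to the CH(OTBS)Ar group, which is the face that leads to the configuration of the target. Three selectivities are needed: cleavage of C2–C3 rather than C3–C4 (secured by the strain between two fully substituted carbons and the tetrasubstituted enolate released), closure at the vinyl terminus rather than return to the four-membered ring or O-closure (both reversible under the Lewis acid, the unstrained ketone being the sink), and ring closure rather than proton loss to an open-chain methoxy enone (secured by base-free, aprotic conditions at low temperature).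

Step 8
Reactants: 16 (6S)-6-allyl-6-[(1R,2S)-1-[(tert-butyldimethylsilyl)oxy]-1-(3,4-dimethoxyphenyl)propan-2-yl]-3,4-dimethoxycyclohex-3-en-1-one
Product: 17 tert-butyl{[(6S)-6-allyl-6-[(1R,2S)-1-[(tert-butyldimethylsilyl)oxy]-1-(3,4-dimethoxyphenyl)propan-2-yl]-3,4-dimethoxycyclohexa-1,3-dien-1-yl]oxy}dimethylsilane
Conditions: TBSOTf, Et3N, CH2Cl2, −78 → 0 °C
Reagents that add atoms: tert-butyldimethylsilyl trifluoromethanesulfonate, CC(C)(C)[Si](C)(C)OS(=O)(=O)C(F)(F)F
Why: Soft enolisation and O-silylation toward the only enolisable α-position (C2) should give the conjugated 1-silyloxy-1,3-diene; the conjugated enone tautomer of 16, if present, converges on the same diene.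

Step 9
Reactants: 17 tert-butyl{[(6S)-6-allyl-6-[(1R,2S)-1-[(tert-butyldimethylsilyl)oxy]-1-(3,4-dimethoxyphenyl)propan-2-yl]-3,4-dimethoxycyclohexa-1,3-dien-1-yl]oxy}dimethylsilane
Product: 18 (6R)-6-allyl-6-[(1R,2S)-1-[(tert-butyldimethylsilyl)oxy]-1-(3,4-dimethoxyphenyl)propan-2-yl]-3,4-dimethoxycyclohexa-2,4-dien-1-one
Conditions: DDQ (1.05 equiv), 2,6-lutidine (0.5 equiv), CH2Cl2, −40 → 0 °C; aq. NaHCO3
Reagents that add atoms: none
Why: DDQ dehydrogenation of a silyl dienol ether (hydride abstraction from the C5 methylene, then desilylation), the known conversion of 1-oxy-1,3-dienes into linear 2,4-dienones; this and all later steps are kept at or below room temperature to avoid a Cope shift of the 6-allyl group.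

Step 10
Reactants: 18 (6R)-6-allyl-6-[(1R,2S)-1-[(tert-butyldimethylsilyl)oxy]-1-(3,4-dimethoxyphenyl)propan-2-yl]-3,4-dimethoxycyclohexa-2,4-dien-1-one
Product: 19 (6R)-6-allyl-6-[(1R,2S)-1-(3,4-dimethoxyphenyl)-1-hydroxypropan-2-yl]-3,4-dimethoxycyclohexa-2,4-dien-1-one
Conditions: HF·pyridine, pyridine, THF, 0 °C → rt
Reagents that add atoms: none
Why: Fluoride cleavage of the benzylic silyl ether under buffered, slightly acidic conditions, so that no alkoxide is available to add to the dienone.

Step 11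
Reactants: 19 (6R)-6-allyl-6-[(1R,2S)-1-(3,4-dimethoxyphenyl)-1-hydroxypropan-2-yl]-3,4-dimethoxycyclohexa-2,4-dien-1-one
Product: 20 (6R)-6-allyl-6-[(1R,2S)-1-acetoxy-1-(3,4-dimethoxyphenyl)propan-2-yl]-3,4-dimethoxycyclohexa-2,4-dien-1-one (target)
Conditions: Ac2O, pyridine, DMAP (cat.), CH2Cl2, 0 °C → rt
Reagents that add atoms: acetic anhydride, CC(=O)OC(C)=O
Why: DMAP-catalysed O-acetylation of the secondary benzylic alcohol, with retention at the carbinol carbon.

## Compound list

1 | 3,4-dimethoxybenzaldehyde | COc1ccc(C=O)cc1OC | starting material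
2 | (Z)-crotylboronic acid pinacol ester | C/C=C\CB1OC(C)(C)C(C)(C)O1 | starting material
3 | 2-{[(1R,2S)-1-(3,4-dimethoxyphenyl)-2-methylbut-3-en-1-yl]oxy}-4,4,5,5-tetramethyl-1,3,2-dioxaborolane | C=C[C@H](C)[C@@H](OB1OC(C)(C)C(C)(C)O1)c2ccc(OC)c(OC)c2 | intermediate (not isolated)
4 | (1R,2S)-1-(3,4-dimethoxyphenyl)-2-methylbut-3-en-1-ol | C=C[C@H](C)[C@@H](O)c1ccc(OC)c(OC)c1 | intermediate
5 | tert-butyl{[(1R,2S)-1-(3,4-dimethoxyphenyl)-2-methylbut-3-en-1-yl]oxy}dimethylsilane | C=C[C@H](C)[C@@H](O[Si](C)(C)C(C)(C)C)c1ccc(OC)c(OC)c1 | intermediate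
6 | 9-[(3S,4R)-4-[(tert-butyldimethylsilyl)oxy]-4-(3,4-dimethoxyphenyl)-3-methylbutyl]-9-borabicyclo[3.3.1]nonane | C12CCCC(CCC1)B2CC[C@H](C)[C@@H](O[Si](C)(C)C(C)(C)C)c3ccc(OC)c(OC)c3 | intermediate (not isolated)
7 | (3S,4R)-4-[(tert-butyldimethylsilyl)oxy]-4-(3,4-dimethoxyphenyl)-3-methylbutan-1-ol | OCC[C@H](C)[C@@H](O[Si](C)(C)C(C)(C)C)c1ccc(OC)c(OC)c1 | intermediate
8 | (3S,4R)-4-[(tert-butyldimethylsilyl)oxy]-4-(3,4-dimethoxyphenyl)-3-methylbutanal | O=CC[C@H](C)[C@@H](O[Si](C)(C)C(C)(C)C)c1ccc(OC)c(OC)c1 | intermediate (not isolated)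
9 | (3S,4R)-4-[(tert-butyldimethylsilyl)oxy]-4-(3,4-dimethoxyphenyl)-3-methylbutanoic acid | OC(=O)C[C@H](C)[C@@H](O[Si](C)(C)C(C)(C)C)c1ccc(OC)c(OC)c1 | intermediate
10 | dilithium (3S,4R)-4-[(tert-butyldimethylsilyl)oxy]-4-(3,4-dimethoxyphenyl)-3-methylbut-1-ene-1,1-bis(olate) | [Li+].[Li+].[O-]C([O-])=C[C@H](C)[C@@H](O[Si](C)(C)C(C)(C)C)c1ccc(OC)c(OC)c1 | intermediate (not isolated)
11 | 2-[(1R,2S)-1-[(tert-butyldimethylsilyl)oxy]-1-(3,4-dimethoxyphenyl)propan-2-yl]pent-4-enoic acid (C2 epimers) | C=CCC(C(=O)O)[C@H](C)[C@@H](O[Si](C)(C)C(C)(C)C)c1ccc(OC)c(OC)c1 | intermediate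
12 | 2,3-dimethoxybuta-1,3-diene | C=C(OC)C(OC)=C | starting material
13 | 2-[(1R,2S)-1-[(tert-butyldimethylsilyl)oxy]-1-(3,4-dimethoxyphenyl)propan-2-yl]pent-4-enoyl chloride (C2 epimers) | C=CCC(C(=O)Cl)[C@H](C)[C@@H](O[Si](C)(C)C(C)(C)C)c1ccc(OC)c(OC)c1 | intermediate (not isolated)
14 | 2-[(1R,2S)-1-[(tert-butyldimethylsilyl)oxy]-1-(3,4-dimethoxyphenyl)propan-2-yl]penta-1,4-dien-1-one (ketene) | C=CCC(=C=O)[C@H](C)[C@@H](O[Si](C)(C)C(C)(C)C)c1ccc(OC)c(OC)c1 | intermediate (not isolated)
15 | 2-allyl-3-methoxy-3-(1-methoxyvinyl)-2-[(1R,2S)-1-[(tert-butyldimethylsilyl)oxy]-1-(3,4-dimethoxyphenyl)propan-2-yl]cyclobutan-1-one (mixture at ring C2 and C3, side-chain centres defined) | C=CCC1([C@H](C)[C@@H](O[Si](C)(C)C(C)(C)C)c2ccc(OC)c(OC)c2)C(=O)CC1(OC)C(OC)=C | intermediate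
16 | (6S)-6-allyl-6-[(1R,2S)-1-[(tert-butyldimethylsilyl)oxy]-1-(3,4-dimethoxyphenyl)propan-2-yl]-3,4-dimethoxycyclohex-3-en-1-one | C=CC[C@@]1([C@H](C)[C@@H](O[Si](C)(C)C(C)(C)C)c2ccc(OC)c(OC)c2)CC(OC)=C(OC)CC1=O | intermediate
17 | tert-butyl{[(6S)-6-allyl-6-[(1R,2S)-1-[(tert-butyldimethylsilyl)oxy]-1-(3,4-dimethoxyphenyl)propan-2-yl]-3,4-dimethoxycyclohexa-1,3-dien-1-yl]oxy}dimethylsilane | C=CC[C@@]1([C@H](C)[C@@H](O[Si](C)(C)C(C)(C)C)c2ccc(OC)c(OC)c2)CC(OC)=C(OC)C=C1O[Si](C)(C)C(C)(C)C | intermediate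
18 | (6R)-6-allyl-6-[(1R,2S)-1-[(tert-butyldimethylsilyl)oxy]-1-(3,4-dimethoxyphenyl)propan-2-yl]-3,4-dimethoxycyclohexa-2,4-dien-1-one | C=CC[C@@]1([C@H](C)[C@@H](O[Si](C)(C)C(C)(C)C)c2ccc(OC)c(OC)c2)C=C(OC)C(OC)=CC1=O | intermediate
19 | (6R)-6-allyl-6-[(1R,2S)-1-(3,4-dimethoxyphenyl)-1-hydroxypropan-2-yl]-3,4-dimethoxycyclohexa-2,4-dien-1-one | C=CC[C@@]1([C@H](C)[C@@H](O)c2ccc(OC)c(OC)c2)C=C(OC)C(OC)=CC1=O | intermediate
20 | (6R)-6-allyl-6-[(1R,2S)-1-acetoxy-1-(3,4-dimethoxyphenyl)propan-2-yl]-3,4-dimethoxycyclohexa-2,4-dien-1-one | C=CC[C@@]1([C@H](C)[C@@H](OC(C)=O)c2ccc(OC)c(OC)c2)C=C(OC)C(OC)=CC1=O | target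

The CIP descriptor at the quaternary carbon changes from S (16, 17) to R (18–20) only because the ring neighbour C5 gains priority on becoming sp2; the geometry is unchanged.

## Summary and risks

Total step count: 11. Longest linear sequence: 11 steps (1 → 20); 2 and 12 are single-step inputs.

**Step 7 (proposed new method).** The zwitterion may lose a proton to an open-chain methoxy enone faster than it recloses, or may reclose with insufficient facial selectivity. The fallback uses known pericyclic chemistry and runs from 15 to 17, replacing steps 7 and 8. Soft enolisation of 15 (TBSOTf, Et3N, CH2Cl2, −78 → 0 °C) should give the 1-silyloxycyclobutene F1. Its conrotatory 4π ring opening, with the methoxy group rotating outward and the 1-methoxyvinyl group inward, should give the (3E)-silyloxytetraene F2, whose central double bond has the geometry needed for cyclisation; direct ionisation and deprotonation of 15 would lead to the same tetraene. Heating (toluene, 100–120 °C, BHT) should then close the same C5–C6 bond by disrotatory 6π electrocyclisation under the same allylic-strain control, giving 17, from which the route continues at step 9.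

**Step 6.** The γ-silyloxy acyl chloride may lactonise with loss of the silyl chloride, or the hindered dialkylketene may dimerise faster than it adds to 12. The fallback runs from 11 to 15 and replaces the free ketene by a keteniminium ion, which is more electrophilic and cannot dimerise. Acid 11 is converted into the dimethylamide F3 (Me2NH·HCl, EDC, HOBt, iPr2NEt, CH2Cl2). F3 is activated with Tf2O and 2,6-di-tert-butyl-4-methylpyridine (CH2Cl2, −20 °C → rt) to the keteniminium triflate F4, which should add 12 in a [2+2] cycloaddition to give the cyclobutaniminium triflate F5. Hydrolysis with aqueous NaHCO3 gives 15.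

**Step 9.** DDQ may abstract hydride from the veratryl benzylic position, undergo cycloaddition with the electron-rich diene, or over-oxidise instead of giving clean dehydrogenation at C5. The fallback runs from 17 to 18 by halogenation–dehydrohalogenation. NBS (THF, −78 °C) should brominate the γ-carbon (C4) of the silyl dienol ether to give the bromo enone F6, and this tertiary α-bromo ether should lose HBr on addition of Et3N (−78 → 0 °C) to give 18.

## Further compounds

F1 | step 7 | tert-butyl{[4-allyl-3-methoxy-3-(1-methoxyvinyl)-4-[(1R,2S)-1-[(tert-butyldimethylsilyl)oxy]-1-(3,4-dimethoxyphenyl)propan-2-yl]cyclobut-1-en-1-yl]oxy}dimethylsilane (mixture at ring C3 and C4) | C=CCC1([C@H](C)[C@@H](O[Si](C)(C)C(C)(C)C)c2ccc(OC)c(OC)c2)C(O[Si](C)(C)C(C)(C)C)=CC1(OC)C(OC)=C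
F2 | step 7 | (3E)-5-[(tert-butyldimethylsilyl)oxy]-6-[(1R,2S)-1-[(tert-butyldimethylsilyl)oxy]-1-(3,4-dimethoxyphenyl)propan-2-yl]-2,3-dimethoxynona-1,3,5,8-tetraene (5,6-double bond geometry not defined) | C=C(OC)/C(OC)=C\C(O[Si](C)(C)C(C)(C)C)=C(CC=C)[C@H](C)[C@@H](O[Si](C)(C)C(C)(C)C)c1ccc(OC)c(OC)c1
F3 | step 6 | 2-[(1R,2S)-1-[(tert-butyldimethylsilyl)oxy]-1-(3,4-dimethoxyphenyl)propan-2-yl]-N,N-dimethylpent-4-enamide (C2 epimers) | C=CCC(C(=O)N(C)C)[C@H](C)[C@@H](O[Si](C)(C)C(C)(C)C)c1ccc(OC)c(OC)c1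
F4 | step 6 | {2-[(1R,2S)-1-[(tert-butyldimethylsilyl)oxy]-1-(3,4-dimethoxyphenyl)propan-2-yl]penta-1,4-dien-1-ylidene}dimethylammonium trifluoromethanesulfonate | C=CCC(=C=[N+](C)C)[C@H](C)[C@@H](O[Si](C)(C)C(C)(C)C)c1ccc(OC)c(OC)c1.[O-]S(=O)(=O)C(F)(F)F
F5 | step 6 | {2-allyl-3-methoxy-3-(1-methoxyvinyl)-2-[(1R,2S)-1-[(tert-butyldimethylsilyl)oxy]-1-(3,4-dimethoxyphenyl)propan-2-yl]cyclobutylidene}dimethylammonium trifluoromethanesulfonate (mixture at ring C2 and C3) | C=CCC1([C@H](C)[C@@H](O[Si](C)(C)C(C)(C)C)c2ccc(OC)c(OC)c2)C(=[N+](C)C)CC1(OC)C(OC)=C.[O-]S(=O)(=O)C(F)(F)F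
F6 | step 9 | (6S)-6-allyl-4-bromo-6-[(1R,2S)-1-[(tert-butyldimethylsilyl)oxy]-1-(3,4-dimethoxyphenyl)propan-2-yl]-3,4-dimethoxycyclohex-2-en-1-one (C4 epimers) | C=CC[C@@]1([C@H](C)[C@@H](O[Si](C)(C)C(C)(C)C)c2ccc(OC)c(OC)c2)CC(Br)(OC)C(OC)=CC1=O
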